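The runs come from a simulation from invented constants, and the scatter is random.

I started from the earliest readings of two earlier runs, which stand here with the flask I was asked about.

in all of them: starting material 0.10 M; gas phase 11 mM (held)
- east: protic impurity 0.014 M; run made earlier
- north: protic impurity 0.022 M; run made earlier
- flask: protic impurity 0.0100 M; time 80 min

| run | time / min | target / % | starting material / % |
|---|---|---|---|
| east | 5.00 | 3.8 | 83.3 |
| east | 12.0 | 6.6 | 77.7 |
| east | 30.0 | 17.9 | 67.9 |
| east | 60.0 | 30.1 | 52.7 |
| north | 15.0 | 8.5 | 69.9 |
| north | 30.0 | 16.8 | 61.7 |
| north | 50.0 | 24.2 | 52.8 |
| north | 60.0 | 27.8 | 48.3 |

(scatter of a reading: 0.5 percentage points)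

- the analysis behind the earlier runs scatters by 0.5 percentage points, standard deviation
- at the start none of the gas phase is in solution

- target at 80 min, in percent of the starting material charged
- the change that raises the amount of target at 80 min, in percent of the starting material charged most ("none" if none brings more than 2 percentage points) (larch / oak / none)
- amount of target at 80 min, in percent of the starting material charged, after oak

- larch: doubling the saturation concentration of gas phase, all else as stated
- oak: doubling the transfer coefficient of the gas phase, all else as stated

By the first east reading at 5.00 min, target and starting material together had already fallen short of the charge by 13 percentage points, against a protic impurity charge of 14.0 % of the starting material. So I counted the impurity as taking starting material one to one. After that reading the east run gave 0.00832 min⁻¹ for the pseudo-first-order constant, the fraction of starting material lost per minute once the early drop is over. The north run gave 0.00821 min⁻¹. The half-life this implies, 83.3 min, is far longer than the early drop lasted, so I took control as passing from impurity to main step within the first minutes.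

I then built the flask up. First came the main step by itself:

target = 1 − exp(−constant × time) = 48.6 %

Next came the impurity, which leaves a pool of 90.0 % of the charge:

target = pool × 48.6 % = 43.8 %

Last came the slow loss. At the final readings the balance fell short of the pool by 3.2 points in the east run and 1.9 points in the north run. I took this as a loss from target, which itself grows with time, so I scaled the mean by the square of the times:

target = 43.8 % − 4.5 points = 39.2 %

I expected oak to change little, and larch to raise the target if the constant follows the gas in solution, which these runs did not test.

The forecast gave 38 %, larch and 38.5 %, holding that “gas transfer is fast and not limiting”.

The flask gave 38.8 %, with larch gaining 14 points and 38.9 % after oak, and these equations ran in it: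

    starting material + protic impurity → quenched substrate (k = 17.3 L mol⁻¹ min⁻¹)
    gas phase ⇌ dissolved gas, rate k2*(csat - [dissolved gas]) (kL = 8.29 min⁻¹)
    starting material + dissolved gas → target (k = 0.736 L mol⁻¹ min⁻¹)
    2 dissolved gas → self-condensation product (k = 0.790 L mol⁻¹ min⁻¹)
    dissolved gas + target → over-reacted product (k = 0.197 L mol⁻¹ min⁻¹)

The target in this flask moved by 5 points when the impurity reached 0.0217 M. The constant and pool put starting material in the flask at 46.3 % at 80 min, and it held 47.4 %. For the neighbour charged with 0.040 M of starting material, they give 38.5 %, and that flask held 39.2 %.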